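**Retrosynthetic overview**
- The usual route (double Suzuki coupling on a dihalo-tetraoxybenzene, then selective acylation of four equivalent central oxygens) is avoided. The central ring is built de novo instead.
- Key step: thermal 4π ring opening / 6π ring closure (Moore-type ring expansion) of a 4-alkenyl-4-benzoyloxycyclobutenone. It gives a hydroquinone monobenzoate whose only free OH is para to the benzoate, so the two different para acyl groups need no selective acylation.
- The cyclobutenone comes from a 3-benzyloxy-4-arylcyclobutenedione (squaric acid, then dibenzyl squarate, then aryllithium) and a cis-β-benzyloxy-α-arylvinyllithium (from 4-benzyloxybenzaldehyde), trapped in the flask with benzoyl chloride.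
- End game: the (S)-3-acetoxybutanoyl group (chiral pool, (S)-3-hydroxybutanoic acid) goes onto the free phenol, then the four benzyl ethers are removed by hydrogenolysis.
- Ring order: both outer aryl rings are bought, the four-membered ring comes from squaric acid, and the central benzene ring is the only ring formed (step 6).

Assumption: (benzyloxymethyl)triphenylphosphonium chloride and, for one fallback, 2-(benzyloxy)-N-methoxy-N-methylacetamide are taken as catalogue compounds; intermediates whose single sp3 ring carbon is later flattened are racemic.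

**Route**

Step 1
Reactants: 1 squaric acid (3,4-dihydroxycyclobut-3-ene-1,2-dione)
Product: 2 3,4-bis(benzyloxy)cyclobut-3-ene-1,2-dione (dibenzyl squarate)
Conditions: BnOH (4 equiv), toluene, reflux, Dean–Stark
Reagents that add atoms: benzyl alcohol, OCc1ccccc1
Why: Azeotropic esterification of a vinylogous acid (addition–elimination, self-catalysed by the strongly acidic squaric acid), the standard way to dialkyl squarates; no stereocentre is involved.

Step 2
Reactants: 3 1-(benzyloxy)-4-bromobenzene; 2 dibenzyl squarate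
Product: 7 3-(benzyloxy)-4-[4-(benzyloxy)phenyl]cyclobut-3-ene-1,2-dione, via aryllithium 4 (not isolated), via lithium alkoxide adduct 5 (not isolated), via hydroxycyclobutenone 6 (not isolated)
Conditions: n-BuLi, THF, −78 °C; add to 2, THF, −78 °C; 1 M HCl quench; then cat. 12 M HCl, CH2Cl2, rt
Reagents that add atoms: water, O
Why: Bromine–lithium exchange, 1,2-addition of the aryllithium to a squarate carbonyl and acid-promoted allylic transposition with loss of benzyl alcohol (Liebeskind–Moore squarate protocol; the new carbonyl oxygen comes from water) give the 3-alkoxy-4-arylcyclobutenedione.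

Step 3
Reactants: 8 4-(benzyloxy)benzaldehyde; 9 (benzyloxymethyl)triphenylphosphonium chloride
Product: 11 1-(benzyloxy)-4-[2-(benzyloxy)ethenyl]benzene (E/Z mixture), via phosphorus ylide 10 (not isolated)
Conditions: KOt-Bu, THF, 0 °C; then 8, 0 °C → rt
Reagents that add atoms: none
Why: Wittig olefination with an alkoxymethylene ylide gives the enol ether; the E/Z ratio does not matter because both isomers converge in step 4.

Step 4
Reactants: 11 1-(benzyloxy)-4-[2-(benzyloxy)ethenyl]benzene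
Product: 13 1-(benzyloxy)-4-[(Z)-2-(benzyloxy)-1-bromoethenyl]benzene, via dibromide 12 (not isolated)
Conditions: Br2 (1.0 equiv), CH2Cl2, −78 °C; then DBU, −78 °C → rt
Reagents that add atoms: bromine, BrBr
Why: Bromination–dehydrobromination of an enol ether (as used for 2-bromoglycals and 2-bromovinyl ethers) puts bromine on the nucleophilic aryl-bearing carbon; loss of the benzylic proton from the oxocarbenium ion should favour the Z isomer, in which the small bromine is cis to OBn and the aryl group is trans.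

Step 5
Reactants: 13 1-(benzyloxy)-4-[(Z)-2-(benzyloxy)-1-bromoethenyl]benzene (1.2 equiv); 7 3-(benzyloxy)-4-[4-(benzyloxy)phenyl]cyclobut-3-ene-1,2-dione
Product: 16 2-(benzyloxy)-3-[4-(benzyloxy)phenyl]-1-{(Z)-2-(benzyloxy)-1-[4-(benzyloxy)phenyl]ethenyl}-4-oxocyclobut-2-en-1-yl benzoate (racemic), via vinyllithium 14 (not isolated), via lithium alkoxide 15 (not isolated)
Conditions: t-BuLi (2.0 equiv per 13), THF, −78 °C; then 7, −78 °C; then BzCl, −78 → −20 °C
Reagents that add atoms: benzoyl chloride, O=C(Cl)c1ccccc1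
Why: Bromine–lithium exchange with retention gives a cis-β-alkoxyvinyllithium (O–Li chelated, stable at −78 °C like (Z)-2-ethoxyvinyllithium) that adds 1,2 to the ketone-like carbonyl of 7 next to the benzyloxy-bearing carbon (the other carbonyl is a deactivated vinylogous ester), and the tertiary alkoxide is O-acylated in the flask; the new sp3 centre is racemic and is destroyed in step 6.

Step 6
Reactants: 16 2-(benzyloxy)-3-[4-(benzyloxy)phenyl]-1-{(Z)-2-(benzyloxy)-1-[4-(benzyloxy)phenyl]ethenyl}-4-oxocyclobut-2-en-1-yl benzoate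
Product: 19 2,5-bis(benzyloxy)-3,6-bis[4-(benzyloxy)phenyl]-4-hydroxyphenyl benzoate, via dienylketene 17 (not isolated), via cyclohexadienone 18 (not isolated)
Conditions: toluene (degassed, 0.02 M), 110 °C
Reagents that add atoms: none
Why: Proposed new method: thermal conrotatory 4π opening of the cyclobutenone (the acyloxy oxygen rotates outward as a lone-pair donor and the alkenyl group inward; the opening is reversible, so the unproductive rotamer returns) gives a dienylketene that closes by 6π electrocyclization onto the enol ether carbon and tautomerizes irreversibly to the phenol, leaving the benzoate para to the new OH; the closest known reaction is the Moore–Liebeskind ring expansion of 4-alkenyl-4-alkoxy- or 4-silyloxycyclobutenones to hydroquinone monoethers, and the new element is an acyloxy group at C4.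

Step 7
Reactants: 20 (S)-3-hydroxybutanoic acid
Product: 21 (S)-3-acetoxybutanoic acid
Conditions: AcCl (neat, 3 equiv), 0 °C → rt; H2O work-up
Reagents that add atoms: acetyl chloride, CC(=O)Cl
Why: O-Acetylation of the secondary alcohol (any mixed anhydride on the acid is hydrolysed on work-up); the stereocentre comes from the chiral pool and no bond to it is broken.

Step 8
Reactants: 21 (S)-3-acetoxybutanoic acid; 19 2,5-bis(benzyloxy)-3,6-bis[4-(benzyloxy)phenyl]-4-hydroxyphenyl benzoate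
Product: 23 4-(benzoyloxy)-2,5-bis(benzyloxy)-3,6-bis[4-(benzyloxy)phenyl]phenyl (3S)-3-(acetyloxy)butanoate, via acid chloride 22 (not isolated)
Conditions: (COCl)2, cat. DMF, CH2Cl2, 0 °C → rt, evaporate; then 19, pyridine, CH2Cl2, 0 °C → rt
Reagents that add atoms: none
Why: Acid chloride formation and pyridine-mediated O-acylation of the only free phenol, which has no ortho hydroxyl to allow acyl migration; the weak base at 0 °C limits E1cB loss of acetate, and the β-stereocentre is not touched.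

Step 9
Reactants: 23 4-(benzoyloxy)-2,5-bis(benzyloxy)-3,6-bis[4-(benzyloxy)phenyl]phenyl (3S)-3-(acetyloxy)butanoate
Product: 24 4-(benzoyloxy)-2,5-dihydroxy-3,6-bis(4-hydroxyphenyl)phenyl (3S)-3-(acetyloxy)butanoate (target)
Conditions: H2 (1 atm), 10% Pd/C, EtOAc, rt; filter through Celite, purify without base
Reagents that add atoms: none
Why: Neutral heterogeneous hydrogenolysis cleaves the four aryl benzyl ethers while aryl esters and the acetate survive, and the absence of base avoids acyl migration between ortho oxygens; the stereocentre is untouched.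

**Compound list**
1 | squaric acid (3,4-dihydroxycyclobut-3-ene-1,2-dione) | O=C1C(=O)C(O)=C1O | starting material
2 | 3,4-bis(benzyloxy)cyclobut-3-ene-1,2-dione (dibenzyl squarate) | O=C1C(=O)C(OCc2ccccc2)=C1OCc1ccccc1 | intermediate
3 | 1-(benzyloxy)-4-bromobenzene | Brc1ccc(OCc2ccccc2)cc1 | starting material
4 | [4-(benzyloxy)phenyl]lithium | [Li]c1ccc(OCc2ccccc2)cc1 | intermediate
5 | lithium 2,3-bis(benzyloxy)-1-[4-(benzyloxy)phenyl]-4-oxocyclobut-2-en-1-olate (racemic) | [Li]OC1(c2ccc(OCc3ccccc3)cc2)C(OCc2ccccc2)=C(OCc2ccccc2)C1=O | intermediate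
6 | 2,3-bis(benzyloxy)-4-[4-(benzyloxy)phenyl]-4-hydroxycyclobut-2-en-1-one (racemic) | OC1(c2ccc(OCc3ccccc3)cc2)C(OCc2ccccc2)=C(OCc2ccccc2)C1=O | intermediate
7 | 3-(benzyloxy)-4-[4-(benzyloxy)phenyl]cyclobut-3-ene-1,2-dione | O=C1C(=O)C(OCc2ccccc2)=C1c1ccc(OCc2ccccc2)cc1 | intermediate
8 | 4-(benzyloxy)benzaldehyde | O=Cc1ccc(OCc2ccccc2)cc1 | starting material
9 | (benzyloxymethyl)triphenylphosphonium chloride | [Cl-].C(OCc1ccccc1)[P+](c1ccccc1)(c1ccccc1)c1ccccc1 | starting material
10 | (benzyloxymethylidene)triphenylphosphorane | C(OCc1ccccc1)=P(c1ccccc1)(c1ccccc1)c1ccccc1 | intermediate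
11 | 1-(benzyloxy)-4-[2-(benzyloxy)ethenyl]benzene (E/Z mixture) | C(=COCc1ccccc1)c1ccc(OCc2ccccc2)cc1 | intermediate
12 | 1-(benzyloxy)-4-[2-(benzyloxy)-1,2-dibromoethyl]benzene (diastereomer mixture) | BrC(C(Br)OCc1ccccc1)c1ccc(OCc2ccccc2)cc1 | intermediate
13 | 1-(benzyloxy)-4-[(Z)-2-(benzyloxy)-1-bromoethenyl]benzene (Br cis to OBn) | Br/C(=C\OCc1ccccc1)c1ccc(OCc2ccccc2)cc1 | intermediate
14 | {(E)-2-(benzyloxy)-1-[4-(benzyloxy)phenyl]ethenyl}lithium (Li cis to OBn) | [Li]/C(=C\OCc1ccccc1)c1ccc(OCc2ccccc2)cc1 | intermediate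
15 | lithium 2-(benzyloxy)-3-[4-(benzyloxy)phenyl]-1-{(Z)-2-(benzyloxy)-1-[4-(benzyloxy)phenyl]ethenyl}-4-oxocyclobut-2-en-1-olate (racemic) | O=C1C(c2ccc(OCc3ccccc3)cc2)=C(OCc2ccccc2)C1(O[Li])/C(=C\OCc2ccccc2)c2ccc(OCc3ccccc3)cc2 | intermediate
16 | 2-(benzyloxy)-3-[4-(benzyloxy)phenyl]-1-{(Z)-2-(benzyloxy)-1-[4-(benzyloxy)phenyl]ethenyl}-4-oxocyclobut-2-en-1-yl benzoate (racemic) | O=C1C(c2ccc(OCc3ccccc3)cc2)=C(OCc2ccccc2)C1(OC(=O)c2ccccc2)/C(=C\OCc2ccccc2)c2ccc(OCc3ccccc3)cc2 | intermediate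
17 | (3Z,5Z)-3,6-bis(benzyloxy)-2,5-bis[4-(benzyloxy)phenyl]-1-oxohexa-1,3,5-trien-4-yl benzoate (dienylketene) | O=C=C(c1ccc(OCc2ccccc2)cc1)/C(OCc1ccccc1)=C(/OC(=O)c1ccccc1)\C(c1ccc(OCc2ccccc2)cc1)=C/OCc1ccccc1 | intermediate
18 | 3,6-bis(benzyloxy)-2,5-bis[4-(benzyloxy)phenyl]-4-oxocyclohexa-1,5-dien-1-yl benzoate (racemic) | O=C1C(c2ccc(OCc3ccccc3)cc2)=C(OCc2ccccc2)C(OC(=O)c2ccccc2)=C(c2ccc(OCc3ccccc3)cc2)C1OCc1ccccc1 | intermediate
19 | 2,5-bis(benzyloxy)-3,6-bis[4-(benzyloxy)phenyl]-4-hydroxyphenyl benzoate | Oc1c(-c2ccc(OCc3ccccc3)cc2)c(OCc2ccccc2)c(OC(=O)c2ccccc2)c(-c2ccc(OCc3ccccc3)cc2)c1OCc1ccccc1 | intermediate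
20 | (S)-3-hydroxybutanoic acid | C[C@H](O)CC(=O)O | starting material
21 | (S)-3-acetoxybutanoic acid | CC(=O)O[C@@H](C)CC(=O)O | intermediate
22 | (S)-3-acetoxybutanoyl chloride | CC(=O)O[C@@H](C)CC(=O)Cl | intermediate
23 | 4-(benzoyloxy)-2,5-bis(benzyloxy)-3,6-bis[4-(benzyloxy)phenyl]phenyl (3S)-3-(acetyloxy)butanoate | CC(=O)O[C@@H](C)CC(=O)Oc1c(-c2ccc(OCc3ccccc3)cc2)c(OCc2ccccc2)c(OC(=O)c2ccccc2)c(-c2ccc(OCc3ccccc3)cc2)c1OCc1ccccc1 | intermediate
24 | 4-(benzoyloxy)-2,5-dihydroxy-3,6-bis(4-hydroxyphenyl)phenyl (3S)-3-(acetyloxy)butanoate | CC(=O)O[C@@H](C)CC(=O)Oc1c(O)c(-c2ccc(O)cc2)c(OC(=O)c2ccccc2)c(O)c1-c1ccc(O)cc1 | target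

**Step count**
Total: 9 steps. Longest linear sequence: 6 steps (1, 2, 5, 6, 8, 9 from squaric acid; equally 3, 4, 5, 6, 8, 9 from 4-(benzyloxy)benzaldehyde).

**Steps most likely to fail, with fallbacks**

Step 6 (ring expansion of an acyloxy-substituted cyclobutenone; not precedented as such, and the enol ether oxygen sits on the inside of the closing triene). The fallback sets out from 7 and 13 and returns at 19. Step 5 is run as written, but alkoxide 15 is trapped with t-BuMe2SiOTf instead of benzoyl chloride. This gives 3-(benzyloxy)-2-[4-(benzyloxy)phenyl]-4-{(Z)-2-(benzyloxy)-1-[4-(benzyloxy)phenyl]ethenyl}-4-[(tert-butyldimethylsilyl)oxy]cyclobut-2-en-1-one F4, a member of the silyl ether class for which the ring expansion is established. Heating in toluene at 110 °C gives 2,5-bis(benzyloxy)-3,6-bis[4-(benzyloxy)phenyl]-4-[(tert-butyldimethylsilyl)oxy]phenol F5. Benzoylation of its free phenol (BzCl, pyridine, cat. DMAP, CH2Cl2) gives 2,5-bis(benzyloxy)-3,6-bis[4-(benzyloxy)phenyl]-4-[(tert-butyldimethylsilyl)oxy]phenyl benzoate F6. HF·pyridine in THF then frees the other oxygen. Because the core is symmetric apart from these two para oxygens, the product is 19 itself. This fallback also covers a sluggish benzoyl trap in step 5.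

Step 4 (Z-selectivity of the bromination–elimination; the E bromide would give a vinyllithium that loses LiOBn to the arylalkyne). The fallback sets out from 3 and returns at 14. Aryllithium 4 (n-BuLi, THF, −78 °C) is acylated with 2-(benzyloxy)-N-methoxy-N-methylacetamide to give 2-(benzyloxy)-1-[4-(benzyloxy)phenyl]ethan-1-one F1. LiN(SiMe3)2 in THF at −78 °C forms the chelated enolate with OLi cis to OBn, and PhNTf2 traps it as (Z)-2-(benzyloxy)-1-[4-(benzyloxy)phenyl]ethenyl trifluoromethanesulfonate F2. Stannylation with Me3SnSnMe3, LiCl and cat. Pd(PPh3)4 in THF at 60 °C proceeds with retention to {(Z)-2-(benzyloxy)-1-[4-(benzyloxy)phenyl]ethenyl}trimethylstannane F3. Tin–lithium exchange with MeLi (THF, −78 °C) gives vinyllithium 14, and step 5 continues unchanged. The geometry is then set by enolate chelation and not by an elimination.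

Step 8 (hindered phenol, and an acid chloride that can lose acetate to give the crotonate). The fallback sets out from 20 and 19 and returns at 23. Acid 20 is silylated on both oxygens (t-BuMe2SiCl, imidazole, DMF) to tert-butyldimethylsilyl (3S)-3-[(tert-butyldimethylsilyl)oxy]butanoate F7. K2CO3 in aqueous MeOH/THF cleaves only the silyl ester to (3S)-3-[(tert-butyldimethylsilyl)oxy]butanoic acid F8. Carbodiimide coupling with 19 (EDC·HCl, cat. DMAP, CH2Cl2) gives 4-(benzoyloxy)-2,5-bis(benzyloxy)-3,6-bis[4-(benzyloxy)phenyl]phenyl (3S)-3-[(tert-butyldimethylsilyl)oxy]butanoate F9; the silyloxy group is a much poorer β-leaving group than acetate. HF·pyridine in THF gives 4-(benzoyloxy)-2,5-bis(benzyloxy)-3,6-bis[4-(benzyloxy)phenyl]phenyl (3S)-3-hydroxybutanoate F10. Ac2O/pyridine at 0 °C then gives 23.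

**Further compounds**
F1 | step 4 | 2-(benzyloxy)-1-[4-(benzyloxy)phenyl]ethan-1-one | O=C(COCc1ccccc1)c1ccc(OCc2ccccc2)cc1
F2 | step 4 | (Z)-2-(benzyloxy)-1-[4-(benzyloxy)phenyl]ethenyl trifluoromethanesulfonate | FC(F)(F)S(=O)(=O)O/C(=C\OCc1ccccc1)c1ccc(OCc2ccccc2)cc1
F3 | step 4 | {(Z)-2-(benzyloxy)-1-[4-(benzyloxy)phenyl]ethenyl}trimethylstannane | C[Sn](C)(C)/C(=C\OCc1ccccc1)c1ccc(OCc2ccccc2)cc1
F4 | step 6 | 3-(benzyloxy)-2-[4-(benzyloxy)phenyl]-4-{(Z)-2-(benzyloxy)-1-[4-(benzyloxy)phenyl]ethenyl}-4-[(tert-butyldimethylsilyl)oxy]cyclobut-2-en-1-one | O=C1C(c2ccc(OCc3ccccc3)cc2)=C(OCc2ccccc2)C1(O[Si](C)(C)C(C)(C)C)/C(=C\OCc2ccccc2)c2ccc(OCc3ccccc3)cc2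
F5 | step 6 | 2,5-bis(benzyloxy)-3,6-bis[4-(benzyloxy)phenyl]-4-[(tert-butyldimethylsilyl)oxy]phenol | Oc1c(-c2ccc(OCc3ccccc3)cc2)c(OCc2ccccc2)c(O[Si](C)(C)C(C)(C)C)c(-c2ccc(OCc3ccccc3)cc2)c1OCc1ccccc1
F6 | step 6 | 2,5-bis(benzyloxy)-3,6-bis[4-(benzyloxy)phenyl]-4-[(tert-butyldimethylsilyl)oxy]phenyl benzoate | O=C(Oc1c(-c2ccc(OCc3ccccc3)cc2)c(OCc2ccccc2)c(O[Si](C)(C)C(C)(C)C)c(-c2ccc(OCc3ccccc3)cc2)c1OCc1ccccc1)c1ccccc1
F7 | step 8 | tert-butyldimethylsilyl (3S)-3-[(tert-butyldimethylsilyl)oxy]butanoate | C[C@H](O[Si](C)(C)C(C)(C)C)CC(=O)O[Si](C)(C)C(C)(C)C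
F8 | step 8 | (3S)-3-[(tert-butyldimethylsilyl)oxy]butanoic acid | C[C@H](O[Si](C)(C)C(C)(C)C)CC(=O)O
F9 | step 8 | 4-(benzoyloxy)-2,5-bis(benzyloxy)-3,6-bis[4-(benzyloxy)phenyl]phenyl (3S)-3-[(tert-butyldimethylsilyl)oxy]butanoate | C[C@H](O[Si](C)(C)C(C)(C)C)CC(=O)Oc1c(-c2ccc(OCc3ccccc3)cc2)c(OCc2ccccc2)c(OC(=O)c2ccccc2)c(-c2ccc(OCc3ccccc3)cc2)c1OCc1ccccc1
F10 | step 8 | 4-(benzoyloxy)-2,5-bis(benzyloxy)-3,6-bis[4-(benzyloxy)phenyl]phenyl (3S)-3-hydroxybutanoate | C[C@H](O)CC(=O)Oc1c(-c2ccc(OCc3ccccc3)cc2)c(OCc2ccccc2)c(OC(=O)c2ccccc2)c(-c2ccc(OCc3ccccc3)cc2)c1OCc1ccccc1
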